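(The rate constants were chosen freely; the run is a simulation.)

A leftover of starting material at the end of a run poses one question: did the enzyme slow down, or did it die? These flasks differ in their charge of starting material.

common to all: enzyme 13 µM; time 80 s

|  | starting material |
|---|---|
| Tuesday's | 0.030 M |
| Monday's | 0.060 M |
| Thursday's | 0.12 M |
| Friday's | 0.25 M |
| Wednesday's | 0.50 M |

* [product] at the end for Tuesday's, Monday's, Thursday's, Friday's, Wednesday's, in this order
* the course of these numbers from the first flask to the last (falls all the way / falls, then rises / hardly changes / rises, then falls / rises all the way)

- "hardly changes" means that all values lie within two and a half points (for a concentration: within two and a half percent of the largest)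
- run time (Tuesday's): 80 s

I begin with the main step alone, at full speed. The enzyme then turns over 138 s⁻¹, so its charge of 13 µM makes 0.143 M of product in 80 s. That is more than Tuesday's, Monday's or Thursday's charge and less than Friday's or Wednesday's. So far, the three smaller flasks are capped by their charge and the two larger by speed.

Now I add the loss: enzyme meeting starting material becomes spent catalyst, with constant 0.038 M⁻¹ s⁻¹. Enzyme is the reagent charged in the smaller amount, and enzyme plus spent catalyst stay at its charge. While starting material stands near its charge, the loss is pseudo-first-order. For Wednesday's this gives 52.6 s: the working life, one over the loss constant times the starting material, in which the enzyme falls by a factor of e. With starting material held at its charge and the main step at top speed, I estimate product as top speed times enzyme charge times working life times (one minus e to the power of minus run time over working life). Wednesday's working life is shorter than the run, so its estimate drops to 0.0735 M. Thursday's working life of 219 s outlasts the run, and its estimate of 0.120 M about equals its charge.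

Last comes the slowing of the main step, which runs at half of top speed when starting material stands at 35 mM. Tuesday's starts below that, so I expect it under its charge of 0.030 M, by an amount I don't reckon. My figures therefore climb to Thursday's and are low again at Wednesday's, but I have no figure for Friday's yet.

The forecast gives 0.0198 M, 0.0467 M, 0.094 M, 0.1045 M and 0.0761 M, so its course rises, then falls. It places the top at Friday's, on the grounds that “At high substrate the enzyme is killed faster in proportion to substrate”.

    starting material + enzyme → spent catalyst (k1 = 0.038 M⁻¹ s⁻¹)
    starting material + enzyme → product + enzyme, rate k2*[starting material]^2.5*[enzyme]/(1 + ([starting material]/Kh2)^2.5) (Kh2 = 35 mM, k2 = 6.0 × 10⁵ M⁻²·⁵ s⁻¹)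

The flasks give 0.0198 M, 0.0467 M, 0.0940 M, 0.104 M and 0.0761 M, and the course, as forecast, rises, then falls. Wednesday's holds 25.2% of its enzyme at 80.0 s, and its working life of 52.6 s puts that share at 21.9%. Friday's working life is 105 s, twice Wednesday's, which makes Friday's estimate 0.100 M, and Friday's flask gives 0.104 M.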